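**Retrosynthetic overview**
1. Target 10 ⇐ acyl shift of the lactone from the 7'-oxygen to the 9'-oxygen in γ-aryl lactone 8 ⇐ borane reduction of lactone acid 7.
2. 7 ⇐ reductive opening of one ring of dilactone 5 through a para-quinone methide. Only the ring whose aryl group keeps a free 4-OH can open, which puts the free phenol on the benzyl arm and the dimethoxyphenyl ring on the carbinol.
3. 5 ⇐ mono-O-methylation of the C2-symmetric dilactone 4 ⇐ resolution of racemic 3.
4. 3 ⇐ 8–8' oxidative phenol coupling of two molecules of ferulic acid 1, with both carboxyl groups trapping the bis(quinone methide) 2.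
5. Ring order: both lactone rings of the bicycle form in step 1 (C8–C8' bond, then two C7–O bonds); one ring is opened in step 4; the surviving lactone is re-closed onto C9' in step 5.

Locants: C7/C8/C9 are the side-chain carbons of ring A (guaiacyl, ends as the benzyl arm); C7'/C8'/C9' are those of ring B (ends as the 3,4-dimethoxyphenyl carbinol arm).

Assumption: the coupling is racemic, so the single enantiomer comes from a chromatographic resolution (step 2); the needed (3S,3aS,6S,6aS) enantiomer is identified by ECD or X-ray and confirmed by the rotation of 10.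

**Step 1**
Reactants: 1 (E)-ferulic acid (two molecules)
Product: 3 racemic (3RS,3aRS,6RS,6aRS)-3,6-bis(4-hydroxy-3-methoxyphenyl)tetrahydro-1H,3H-furo[3,4-c]furan-1,4-dione, via bis(quinone methide) diacid 2 (not isolated)
Conditions: FeCl3·6H2O (1.05 equiv), H2O–EtOH 4:1, rt, slow addition at high dilution; crystallisation/chromatography
Reagents that add atoms: none
Why: One-electron oxidation of the phenol by trivalent iron gives the phenoxyl radical, 8–8' radical coupling (biomimetic oxidative phenol coupling) gives 2, and each carboxyl group then adds 1,6 to the opposite quinone methide, so the cis ring fusion at C8/C8' is forced by the bicyclo[3.3.0] skeleton and both aryl groups settle exo, as a racemate (8–5' and 8–O–4' dimers limit the expected yield to about 15–25%).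

**Step 2**
Reactants: 3 racemic dilactone
Product: 4 (3S,3aS,6S,6aS)-3,6-bis(4-hydroxy-3-methoxyphenyl)tetrahydro-1H,3H-furo[3,4-c]furan-1,4-dione
Conditions: preparative SFC, amylose tris(3,5-dimethylphenylcarbamate) stationary phase, CO2–MeOH, 35 °C
Reagents that add atoms: none
Why: Chromatographic resolution on a chiral stationary phase separates the rigid C2-symmetric racemate without any bond change, and the enantiomer kept fixes the absolute configuration of all stereocenters carried forward.

**Step 3**
Reactants: 4 (3S,3aS,6S,6aS)-dilactone bis-phenol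
Product: 5 (3S,3aS,6S,6aS)-3-(3,4-dimethoxyphenyl)-6-(4-hydroxy-3-methoxyphenyl)tetrahydro-1H,3H-furo[3,4-c]furan-1,4-dione
Conditions: CH2N2 (1.0 equiv, Et2O), MeOH–1,4-dioxane, 0 °C to rt; chromatography, recovered 4 recycled
Reagents that add atoms: diazomethane, C=[N+]=[N-]
Why: Phenol O-methylation with diazomethane runs without base, so no phenoxide forms that could open the base-labile benzylic lactones, and because 4 is C2-symmetric either phenol gives the same mono-ether (statistical, about 45% per pass) with no stereocenter touched.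

**Step 4**
Reactants: 5 mono-methyl dilactone
Product: 7 (2S,3S,4R)-2-(3,4-dimethoxyphenyl)-4-(4-hydroxy-3-methoxybenzyl)-5-oxooxolane-3-carboxylic acid, via para-quinone methide 6 (not isolated)
Conditions: NaBH4 (6 equiv), THF–EtOH–H2O, 0 °C to rt; then 1 M HCl to pH 2
Reagents that add atoms: none
Why: In the mildly basic borohydride medium only ring A, which still has a free para-hydroxyl, can expel its benzylic carboxylate (E1cB-type quinone methide formation), and irreversible 1,6-hydride addition to 6 leaves C7 as CH2 (a chemical copy of the pinoresinol–lariciresinol reductase step), while the ring B lactone cannot ionise and C8, C8', C7' are untouched (the C8 descriptor changes from S to R only through CIP priorities).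

**Step 5**
Reactants: 7 lactone acid
Product: 10 (3R,4R)-4-[(S)-(3,4-dimethoxyphenyl)(hydroxy)methyl]-3-(4-hydroxy-3-methoxybenzyl)oxolan-2-one, via hydroxymethyl lactone 8 (not isolated), via dihydroxy acid 9 (not isolated)
Conditions: BH3·SMe2 (3.5 equiv), THF, 0 °C to rt; MeOH quench; LiOH (5 equiv), THF–H2O, 0 °C to rt; 1 M HCl to pH 3, rt, 12 h
Reagents that add atoms: lithium hydroxide, [Li+].[OH-] (its oxygen enters the carboxylate and can remain as the lactone carbonyl oxygen)
Why: Chemoselective borane reduction takes the free carboxylic acid to CH2OH much faster than it attacks the lactone, and saponification–relactonisation (translactonisation through hydroxy acid 9) then closes the carboxyl onto the primary 9'-hydroxyl rather than the hindered benzylic one, giving the less strained trans-disubstituted lactone without breaking any bond to C8, C8' or C7', so the centres set in step 1 appear as 3R,4R and carbinol S.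

**Compound list**
1 | (E)-ferulic acid, (E)-3-(4-hydroxy-3-methoxyphenyl)prop-2-enoic acid | COc1cc(/C=C/C(=O)O)ccc1O | starting material
2 | (2RS,3RS)-2,3-bis[(3-methoxy-4-oxocyclohexa-2,5-dien-1-ylidene)methyl]butanedioic acid (racemate, the 2R,3R enantiomer drawn) | COC1=CC(=C[C@@H](C(=O)O)[C@H](C(=O)O)C=C2C=CC(=O)C(OC)=C2)C=CC1=O | intermediate
3 | racemic (3RS,3aRS,6RS,6aRS)-3,6-bis(4-hydroxy-3-methoxyphenyl)tetrahydro-1H,3H-furo[3,4-c]furan-1,4-dione, cis-fused, both aryl groups exo (the all-S enantiomer drawn) | COc1cc([C@H]2OC(=O)[C@@H]3[C@@H](c4ccc(O)c(OC)c4)OC(=O)[C@H]23)ccc1O | intermediate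
4 | (3S,3aS,6S,6aS)-3,6-bis(4-hydroxy-3-methoxyphenyl)tetrahydro-1H,3H-furo[3,4-c]furan-1,4-dione | COc1cc([C@H]2OC(=O)[C@@H]3[C@@H](c4ccc(O)c(OC)c4)OC(=O)[C@H]23)ccc1O | intermediate
5 | (3S,3aS,6S,6aS)-3-(3,4-dimethoxyphenyl)-6-(4-hydroxy-3-methoxyphenyl)tetrahydro-1H,3H-furo[3,4-c]furan-1,4-dione | COc1ccc([C@H]2OC(=O)[C@@H]3[C@@H](c4ccc(O)c(OC)c4)OC(=O)[C@H]23)cc1OC | intermediate
6 | (2S,3S,4R)-2-(3,4-dimethoxyphenyl)-4-[(3-methoxy-4-oxocyclohexa-2,5-dien-1-ylidene)methyl]-5-oxooxolane-3-carboxylic acid (present as its sodium carboxylate; methide geometry not defined) | COC1=CC(=C[C@H]2C(=O)O[C@H](c3ccc(OC)c(OC)c3)[C@H]2C(=O)O)C=CC1=O | intermediate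
7 | (2S,3S,4R)-2-(3,4-dimethoxyphenyl)-4-(4-hydroxy-3-methoxybenzyl)-5-oxooxolane-3-carboxylic acid (aryl trans to CO2H, benzyl cis to CO2H) | COc1cc(C[C@H]2C(=O)O[C@H](c3ccc(OC)c(OC)c3)[C@H]2C(=O)O)ccc1O | intermediate
8 | (3R,4R,5S)-5-(3,4-dimethoxyphenyl)-3-(4-hydroxy-3-methoxybenzyl)-4-(hydroxymethyl)oxolan-2-one | COc1cc(C[C@H]2C(=O)O[C@H](c3ccc(OC)c(OC)c3)[C@H]2CO)ccc1O | intermediate
9 | (2R,3R)-3-[(S)-(3,4-dimethoxyphenyl)(hydroxy)methyl]-4-hydroxy-2-(4-hydroxy-3-methoxybenzyl)butanoic acid (lithium salt before acidification) | COc1cc(C[C@@H](C(=O)O)[C@H](CO)[C@H](O)c2ccc(OC)c(OC)c2)ccc1O | intermediate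
10 | (3R,4R)-4-[(S)-(3,4-dimethoxyphenyl)(hydroxy)methyl]-3-(4-hydroxy-3-methoxybenzyl)oxolan-2-one | COc1cc(C[C@H]2C(=O)OC[C@@H]2[C@H](O)c2ccc(OC)c(OC)c2)ccc1O | target

**Totals**
Total step count: 5. Longest linear sequence: 5 steps (1 → 3 → 4 → 5 → 7 → 10).

**Steps most likely to fail, with fallbacks**

Step 1 (with the resolution of step 2): the coupling is low-yielding, gives other dimer types, and is racemic. The fallback sets out from 1 and comes back at 4, replacing steps 1 and 2 by an auxiliary-controlled enolate coupling that needs no resolution.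
- Hydrogenation of 1 (H2, Pd/C, EtOAc) gives 3-(4-hydroxy-3-methoxyphenyl)propanoic acid F1.
- Pivaloyl chloride (2.2 equiv)/Et3N esterifies the phenol and forms the mixed anhydride; the lithium salt of (4S)-4-isopropyl-1,3-oxazolidin-2-one (n-BuLi, THF, −78 °C) then gives 2-methoxy-4-{3-[(4S)-4-isopropyl-2-oxo-1,3-oxazolidin-3-yl]-3-oxopropyl}phenyl pivalate F2.
- Oxidative homocoupling of its lithium enolate (LiN(iPr)2, THF, −78 °C; then TiCl4) gives, under control of the two auxiliaries, the (2R,3R)-2,3-bis[(3-methoxy-4-pivaloyloxyphenyl)methyl]succinyl bis-imide F3.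
- LiOH/H2O2 (THF–H2O) removes both auxiliaries and both pivalates to give (2R,3R)-2,3-bis(4-hydroxy-3-methoxybenzyl)butanedioic acid F4.
- DDQ (2.1 equiv, 1,4-dioxane, rt) dehydrogenates both para-hydroxybenzyl positions to the 2R,3R enantiomer of 2, which closes to 4 exactly as in step 1.

Step 4: quinone methide 6 may tautomerise to the benzylidene lactone before hydride reaches it, or borohydride may attack the lactone. The fallback sets out from 5 and comes back at 7.
- Thiophenol (1.5 equiv) with catalytic Et3N in MeCN at rt opens the same ring; the thiolate adds 1,6 to 6 far faster than 6 can tautomerise, giving (2S,3S,4R)-2-(3,4-dimethoxyphenyl)-4-[(4-hydroxy-3-methoxyphenyl)(phenylsulfanyl)methyl]-5-oxooxolane-3-carboxylic acid F5 (both epimers at the sulfur-bearing carbon).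
- Reductive desulfurisation with Ni2B (from NiCl2·6H2O and NaBH4, MeOH–THF, 0 °C) cleaves the benzylic C–S bond and gives 7.

Step 5: the hydroxy acid 9 may re-close onto the benzylic hydroxyl and return 8, or the telescoped sequence may be messy. The fallback sets out from 8 (isolated after the borane reduction and methanol quench) and comes back at 10.
- Appel iodination (PPh3, I2, imidazole, CH2Cl2, 0 °C) converts only the primary alcohol, giving (3R,4S,5S)-5-(3,4-dimethoxyphenyl)-3-(4-hydroxy-3-methoxybenzyl)-4-(iodomethyl)oxolan-2-one F6.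
- LiOH (THF–H2O, rt) saponifies the γ-aryl lactone, and the freed C9 carboxylate displaces the iodide in a 5-exo-tet O-alkylation; acidification to pH 4 gives 10. The direction of ring closure is then set by the leaving group, not by competition between two hydroxyls.

**Further compounds**
F1 | step 1 | 3-(4-hydroxy-3-methoxyphenyl)propanoic acid | COc1cc(CCC(=O)O)ccc1O
F2 | step 1 | 2-methoxy-4-{3-[(4S)-4-isopropyl-2-oxo-1,3-oxazolidin-3-yl]-3-oxopropyl}phenyl pivalate | COc1cc(CCC(=O)N2[C@@H](C(C)C)COC2=O)ccc1OC(=O)C(C)(C)C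
F3 | step 1 | (2R,3R)-2,3-bis[(3-methoxy-4-pivaloyloxyphenyl)methyl]-1,4-bis[(4S)-4-isopropyl-2-oxo-1,3-oxazolidin-3-yl]butane-1,4-dione | COc1cc(C[C@@H](C(=O)N2[C@@H](C(C)C)COC2=O)[C@H](C(=O)N2[C@@H](C(C)C)COC2=O)Cc2ccc(OC(=O)C(C)(C)C)c(OC)c2)ccc1OC(=O)C(C)(C)C
F4 | step 1 | (2R,3R)-2,3-bis(4-hydroxy-3-methoxybenzyl)butanedioic acid | COc1cc(C[C@@H](C(=O)O)[C@H](C(=O)O)Cc2ccc(O)c(OC)c2)ccc1O
F5 | step 4 | (2S,3S,4R)-2-(3,4-dimethoxyphenyl)-4-[(4-hydroxy-3-methoxyphenyl)(phenylsulfanyl)methyl]-5-oxooxolane-3-carboxylic acid | COc1cc(C(Sc2ccccc2)[C@H]2C(=O)O[C@H](c3ccc(OC)c(OC)c3)[C@H]2C(=O)O)ccc1O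
F6 | step 5 | (3R,4S,5S)-5-(3,4-dimethoxyphenyl)-3-(4-hydroxy-3-methoxybenzyl)-4-(iodomethyl)oxolan-2-one | COc1cc(C[C@H]2C(=O)O[C@H](c3ccc(OC)c(OC)c3)[C@H]2CI)ccc1O
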